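You read each flask at 8.0 s, and what you want from that reading is how far propagation has got by then, which is a time integral.

| flask | free monomer | capture agent | initiator | temperature | time | remark |
|---|---|---|---|---|---|---|
| delta | 18 mM (in portions, 2) | 0.360 mM | 1 mol% | 100 °C | 8.0 s | the portions of free monomer follow each other after 1.5 s, the first at the start |
| theta | 18 mM (in portions, 2) | 0.360 mM | 1 mol% | 70 °C | 8.0 s | the portions of free monomer follow each other after 1.5 s, the first at the start |

    free monomer + initiator → living end + monomer in chains (k1 = 6.7 /M/s, Ea1 = 55.0 kJ/mol)
    free monomer + living end → monomer in chains + living end, rate k2*[living end]*[free monomer] (k2 = 520 /M/s, Ea2 = 52.0 kJ/mol)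
    living end + capture agent → trapped intermediate (k3 = 170 /M/s, Ea3 = 46.0 kJ/mol)
    2 living end ⇌ resting dimer, settled at all times (K4 = 1800 /M, ΔH4 = −16.0 kJ/mol)
    (constants at 100 °C)

- where a step has two of a species, its rate is k times that concentration squared, and two are used at each turn
- constants are those at 100 °C; use the activation energies and enthalpies for any other temperature

- the flask that comes out highest in amount of monomer in chains, in percent of the free monomer charged, or "all alike" when all lie within 1.5 percentage points (delta / theta / all alike)
- monomer in chains at the end, in percent of the free monomer charged, delta
- monomer in chains at the end, in percent of the free monomer charged, theta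

Step 2 is first order in free monomer, so the monomer surviving goes as e^(−D), where D = k∫[L]dt, k is the constant of step 2 and [L] is the living end concentration. Conversion is then 1 − e^(−D). Take delta and read the loading on the whole charge, so the initiator starts at N = 0.180 mM. With free monomer nearly constant, initiation is pseudo-first-order at α = 0.121 /s, and propagation has the scale P = kN = 0.0936 /s. If every initiator becomes a lasting living end, D = P[t − (1 − e^(−αt))/α], which is 0.268, or 23.5 % conversion.

That estimate is too generous in two ways. For the first 1.5 s half of the free monomer stands in delta, so the integral of monomer over time is that of a full charge over τ = 7.25 s. Capture also matters: the capture agent is twice the initiator charge, so half of it stays even if every initiator ends up trapped; I hold it constant, and it removes living ends at γ = 0.0612 /s. That is a lifetime of 16.3 s, longer than the reading time but not negligible beside it. Integrating the two first-order steps in closed form, with τ as the clock of both as a rough step, gives the propagation dose D = Pα/(α−γ)·[(1 − e^(−γτ))/γ − (1 − e^(−ατ))/α], which for delta is 0.194, or 17.6 % conversion.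

One doubt remains. The resting dimer holds ends out of propagation, and with 0.0821 mM of ends reckoned for the reading in delta, the ratio of bound to free ends there comes to about 0.295, and to less earlier, while the ends are still fewer. So my delta figure is somewhat high, though this is a trim and not a collapse. Theta slows steps 1 and 2 by 4.7 and 4.3, and early on D follows their product, so I commit to delta as the higher flask.

The forecast also names delta, with 16 % for delta and 1.4 % for theta, a delta value below mine. Its ground: “Initiation is slow and sets the pace”.

The simulation gives 15.5 % for delta and 1.36 % for theta, so delta is highest and the forecast stands, with my delta figure high by 2.1 percentage points. In delta, step 2 had 28 % of its turnover up to the reading behind it at 4.00 s, and the other 72.0 % came after that. With the constants of steps 1, 2 and 3 slowed by 4.7, 4.3 and 3.7, the dose for theta is 0.0131, or 1.30 % conversion.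

Now take the neighbour of delta charged with 7.2 mM of free monomer, capture agent still at 0.360 mM. Here α and N shrink with the charge and γ stays, so the dose is 0.0366, or 3.59 % conversion. The computed flask gives 3.72 %.

The constants used here stand for no real mixture.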